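## Analysis of the target

Broussoflavonol B is a flavone: benzo ring A is fused to the pyran-4-one ring C, and the catechol ring B sits on C2. Ring A is hexasubstituted. It carries O1 at C8a, the carbonyl carbon C4 at C4a, free hydroxyls at C5 and C7, and 3-methylbut-2-enyl (prenyl) groups at C6 and C8. C3 carries a methyl ether, while all four phenols are free. There is no stereocentre, and each prenyl double bond ends in two methyl groups, so no alkene geometry has to be set. The prenyl groups are the sensitive part: acid adds the flanking hydroxyls across them to give chromans, electrophilic halogen attacks them, and hydrogenation saturates them. The catechol and the phloroglucinol nucleus are also easily oxidised. The difficulty is ring A: six substituents must be placed in the right order, and the acyl carbon C4 must go onto a crowded, acid-sensitive ring for which Friedel–Crafts or Houben–Hoesch acylation is unattractive. The strategy rests on C4a and C8a. They are neighbours, they carry C4 and O1, and they are flanked by the C5 oxygen and the C8 prenyl group. This pair is read as an aryne across which a carboxylic acid is added, so that its oxygen becomes O1 and its acyl carbon becomes C4.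

## Retrosynthetic reasoning

**24 to 22.** The O1–C2 bond of ring C and the four acetal O–CH2 bonds are cut, which leads through the protected flavone 23 to the 1,3-diketone 22. The 3-methoxy group is already the substituent on the central carbon of 22. The trioxygenated diprenylphenyl unit of 22 is symmetric about its bond to C4, so either ortho oxygen closes to the same flavone and the order of closure and acetal loss does not matter. The forward step needs acid mild enough to spare the prenyl groups.

**22 to 21.** The bond between C3 and the ring B carbonyl (C2–C3 of the flavone) is cut. It is formed by an intramolecular O-to-C acyl shift from phenol ester 21. This replaces an intermolecular Claisen condensation at a hindered ketone, and the ketone has only one enolisable position.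

**21 to 17 and 20.** The ester C–O bond is cut. A carbodiimide coupling is chosen over an acid chloride, because the acetals of 20 would not survive chloride-forming reagents. Acid 20 goes back through ester 19 to the commercial ester 18.

**17 to 14 and 15.** The C4a–C4 and C8a–O1 bonds are cut together. The forward reaction generates aryne 16 from silyl triflate 14 and adds the carboxylate of 15 across it. This puts the acyl group on the ring without any Lewis or protic acid and delivers the free phenol needed for the acyl shift. The forward step must add oxygen at C8a and carbon at C4a, not the reverse.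

**14 to 13 to 12.** The S–O bond of the triflate is cut, then the carbamate C–O bond. The carbamate is kept until here because it is the group that directs the two preceding metalations.

**12 to 10 and 4, 10 to 8.** One C–C bond (prenyl) and one C–Si bond are cut. Both are made by carbamate-directed ortho-lithiation. Silicon is delivered to a carbanion, so no electrophilic bromination of a prenylated phenol is needed. Silicon goes in first, when the two ortho positions are equivalent. The prenyl group follows at the last ring position, where the carbamate has no benzylic or allylic hydrogen beside it that could be removed instead.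

**8 to 6 to 3 and 4.** The carbamate is exchanged for a triisopropylsilyl ether, and the first prenyl C–C bond is cut. The bulky silyl ether shields its own ortho positions, so lithiation of 3 can only occur between the two acetal oxygens. The oxygen para to this first prenyl group is the one that ends as the triflate.

**3 to 2 to 1.** The silyl ether and two acetals are removed to reach phloroglucinol 1. Two acetals on three equivalent hydroxyls is a statistical protection, accepted at the first step on a cheap starting material.

## Alternatives that were turned down

**Alternative 1:** Ring A is built from non-aromatic fragments.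
- Disconnection: three ring A carbon–carbon bonds are cut, giving cyclobutenone A2 and siloxyalkyne A3.
- Forward key step: heating A2 with A3 opens the cyclobutenone to a vinylketene, which adds to the alkyne; ring opening and six-electron closure then give phenol A1.
- For: the positions of both prenyl groups and all three oxygens follow from the connectivity of the fragments. No sequential metalation is needed, and the conditions are neutral and thermal. On regiocontrol of the prenyl groups this is stronger than the chosen route, which spends five steps on it.
- Against: A2 and A3 each need several steps and are hydrolytically fragile. A1 still lacks C4, so acylation of the crowded, acid-sensitive ring remains to be solved after the key step, and the two bulky silyl ethers would have to be exchanged.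
- Comparison: the chosen strategy starts from a cheap aromatic compound and brings in C4 with its methoxymethyl chain together with O1 in one acid-free step, which is the problem Alternative 1 leaves open.

**Alternative 2:** The 1,3-diketone is masked as an isoxazole.
- Disconnection: C2–C3 is cut and the diketone is recognised as isoxazole A4.
- Forward key step: nitrile oxide A5 reacts with the sodium enolate of ketone A6, and loss of water gives A4.
- For: the union is convergent and only mildly basic, the regiochemistry of enolate addition is dependable, and the isoxazole is a robust storage form. A6 should be available by lithiation and acylation of a tris-acetal in fewer steps than ketone 17 of the chosen route; on this point the alternative is stronger.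
- Against: nitrile oxides also add to alkenes, and A6 carries two prenyl groups; they also dimerise. The enolate of a di-ortho-substituted aryl ketone is hindered. Afterwards the N–O bond must be cleaved reductively without touching the prenyl groups, the enaminone hydrolysed, one ortho acetal removed and ring C closed.
- Comparison: that is four operations where the acyl shift of the chosen route needs two. The chosen strategy delivers the phenol already free and introduces no nitrogen that must be removed.

**Alternative 3:** Ring C is closed at C3–C4.
- Disconnection: the C3–C4 bond is cut, giving acid A8, which carries the enol ether on O1.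
- Forward key step: A8 is converted to its acid chloride and the enol ether carbon attacks it, closing ring C to A7. A7 is the same compound as 23 of the chosen route.
- For: the pyranone forms directly with the 3-methoxy group in place, no diketone is needed, and the six-membered closure is favourable. If A8 were in hand, the end game would be as short as that of the chosen route or shorter.
- Against: A8 is hard to make. It needs an O1–C2 bond to a 1-aryl-2-methoxyvinyl unit on a phenol flanked by a prenyl group and a carboxyl group, and it needs a carboxylation of the hexasubstituted ring. The enol ether and four acetals are unlikely to survive acid chloride formation and the electrophilic closure.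
- Comparison: the chosen route reaches the same compound 23 by a base-mediated acyl shift and one mild acid step, and keeps every acid-labile group away from chloride-forming reagents.

Key step: step 9

Remark on the chemistry: diketone 22 is drawn in its keto form; it should exist as a mixture of keto, enol and cyclic hemiketal forms, and its central carbon is configurationally labile and becomes sp2 in step 14.

## Route

Step 1
Reactants: 1 phloroglucinol
Product: 2 3,5-bis(methoxymethoxy)phenol
Conditions: MOMCl (2.1 equiv), i-Pr2NEt, CH2Cl2–DMF, 0 °C to rt
Reagents that add atoms: chloromethyl methyl ether, COCCl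
Why: Williamson-type acetal formation on a phenoxide; the protection is statistical, and the bis-ether should be separable from mono- and tris-ether, which can be recycled.

Step 2
Reactants: 2 3,5-bis(methoxymethoxy)phenol
Product: 3 [3,5-bis(methoxymethoxy)phenoxy]tri(propan-2-yl)silane
Conditions: TIPSCl, imidazole, DMF, rt
Reagents that add atoms: chlorotri(propan-2-yl)silane, CC(C)[Si](Cl)(C(C)C)C(C)C
Why: Standard silylation of a phenol; the bulky silyl ether marks the oxygen that will become the triflate and shields its two ortho positions from lithiation.

Step 3
Reactants: 3 [3,5-bis(methoxymethoxy)phenoxy]tri(propan-2-yl)silane; 4 prenyl bromide (1-bromo-3-methylbut-2-ene)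
Product: 6 [3,5-bis(methoxymethoxy)-4-(3-methylbut-2-enyl)phenoxy]tri(propan-2-yl)silane, via aryllithium 5 (not isolated)
Conditions: n-BuLi, THF, 0 °C; CuBr·SMe2 (cat.), 4, −78 °C to rt
Reagents that add atoms: none
Why: Directed ortho-lithiation between the two acetal oxygens, the only position not shielded by the silyl ether, followed by copper-catalysed allylic substitution at the primary carbon of 4.

Step 4
Reactants: 6 [3,5-bis(methoxymethoxy)-4-(3-methylbut-2-enyl)phenoxy]tri(propan-2-yl)silane
Product: 8 3,5-bis(methoxymethoxy)-4-(3-methylbut-2-enyl)phenyl N,N-diethylcarbamate, via tetrabutylammonium phenoxide 7 (not isolated)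
Conditions: TBAF, THF, 0 °C; then Et2NCOCl, 0 to 50 °C
Reagents that add atoms: N,N-diethylcarbamoyl chloride, CCN(CC)C(Cl)=O
Why: Fluoride cleaves the aryl silyl ether and the phenoxide set free is acylated in the same flask by the carbamoyl chloride; the carbamate is the strong directing group needed for the next two steps.

Step 5
Reactants: 8 3,5-bis(methoxymethoxy)-4-(3-methylbut-2-enyl)phenyl N,N-diethylcarbamate
Product: 10 3,5-bis(methoxymethoxy)-4-(3-methylbut-2-enyl)-2-(trimethylsilyl)phenyl N,N-diethylcarbamate, via aryllithium 9 (not isolated)
Conditions: s-BuLi, TMEDA, THF, −78 °C; TMSCl, −78 °C to rt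
Reagents that add atoms: chlorotrimethylsilane, C[Si](C)(C)Cl
Why: Carbamate-directed ortho-lithiation, reinforced by the neighbouring acetal oxygen; the two ortho positions are equivalent, so there is no regiochemical question, and the fast silyl quench at −78 °C should outrun an anionic ortho-Fries shift.

Step 6
Reactants: 10 3,5-bis(methoxymethoxy)-4-(3-methylbut-2-enyl)-2-(trimethylsilyl)phenyl N,N-diethylcarbamate; 4 prenyl bromide
Product: 12 3,5-bis(methoxymethoxy)-2,4-bis(3-methylbut-2-enyl)-6-(trimethylsilyl)phenyl N,N-diethylcarbamate, via aryllithium 11 (not isolated)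
Conditions: s-BuLi, TMEDA, THF, −78 °C; CuBr·SMe2 (cat.), 4, −78 to −20 °C
Reagents that add atoms: none
Why: Second carbamate-directed ortho-lithiation at the last ring hydrogen, with silicon blocking the other ortho position, then copper-catalysed allylic substitution. The only benzylic and allylic hydrogens lie away from the carbamate, so ring metalation should be preferred over lateral metalation.

Step 7
Reactants: 12 3,5-bis(methoxymethoxy)-2,4-bis(3-methylbut-2-enyl)-6-(trimethylsilyl)phenyl N,N-diethylcarbamate
Product: 13 3,5-bis(methoxymethoxy)-2,4-bis(3-methylbut-2-enyl)-6-(trimethylsilyl)phenol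
Conditions: LiAlH4, THF, 0 °C to reflux; aq. potassium sodium tartrate
Reagents that add atoms: none
Why: Hydride reduction cleaves the aryl carbamate to the phenol under conditions that leave the acetals, the prenyl groups and the aryl–silicon bond untouched; the neutral work-up avoids protodesilylation of the electron-rich arylsilane.

Step 8
Reactants: 13 3,5-bis(methoxymethoxy)-2,4-bis(3-methylbut-2-enyl)-6-(trimethylsilyl)phenol
Product: 14 3,5-bis(methoxymethoxy)-2,4-bis(3-methylbut-2-enyl)-6-(trimethylsilyl)phenyl trifluoromethanesulfonate
Conditions: Tf2O, pyridine, CH2Cl2, −78 to 0 °C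
Reagents that add atoms: trifluoromethanesulfonic anhydride, O=S(=O)(OS(=O)(=O)C(F)(F)F)C(F)(F)F
Why: O-sulfonylation of an ortho-silyl phenol, the usual last step towards an ortho-silylaryl triflate; pyridine buffers the medium so that acetals and arylsilane persist.

Step 9
Reactants: 14 3,5-bis(methoxymethoxy)-2,4-bis(3-methylbut-2-enyl)-6-(trimethylsilyl)phenyl trifluoromethanesulfonate; 15 methoxyacetic acid
Product: 17 1-[2-hydroxy-4,6-bis(methoxymethoxy)-3,5-bis(3-methylbut-2-enyl)phenyl]-2-methoxyethanone, via aryne 16 (not isolated)
Conditions: 15 (2 equiv), Cs2CO3 (1 equiv), MeOH, rt, then evaporation and drying; 14, CsF, THF, 125 °C (sealed tube); AcOH quench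
Reagents that add atoms: none
Why: Fluoride attacks silicon of 14 and the aryl anion expels triflate, giving aryne 16, whose triple bond lies between the future C4a and C8a. The carboxylate oxygen of cesium methoxyacetate adds to C8a and leaves the negative charge on C4a, next to the acetal oxygen at C5. That aryl anion attacks the carbonyl of the aryl ester just formed through a four-membered transition state (4-exo-trig), and the benzoxetene alkoxide opens to the ortho-acyl phenoxide; this is an overall anionic O-to-C acyl shift and no ring remains in the product. The closest known reaction type is the fluoride-induced insertion of arynes into the carbon–oxygen bond of carboxylic acids to give ortho-hydroxyaryl ketones, one of the aryne sigma-bond insertions. No stereocentre is formed. The selectivity needed is regiochemical: the inductively withdrawing C5 oxygen distorts the aryne so that the remote carbon C8a is the more electrophilic end and the charge develops beside oxygen, which should outweigh the modest steric bias of the C8 prenyl group. The carboxylate is used as a dried, preformed salt so that no proton source can quench the aryl anion before the acyl shift, and the high temperature in THF favours the intramolecular step. An intramolecular ene reaction of the neighbouring prenyl group is geometrically out of reach, and the excess of carboxylate should outrun the intermolecular one.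

Step 10
Reactants: 18 methyl 3,4-dihydroxybenzoate
Product: 19 methyl 3,4-bis(methoxymethoxy)benzoate
Conditions: MOMCl, i-Pr2NEt, CH2Cl2, 0 °C to rt
Reagents that add atoms: chloromethyl methyl ether, COCCl
Why: Acetal protection of both catechol hydroxyls, with the carboxyl group masked as its methyl ester.

Step 11
Reactants: 19 methyl 3,4-bis(methoxymethoxy)benzoate
Product: 20 3,4-bis(methoxymethoxy)benzoic acid
Conditions: LiOH, THF–MeOH–H2O, 50 °C; then 1 M HCl to pH 4, 0 °C
Reagents that add atoms: lithium hydroxide, [Li+].[OH-]
Why: Saponification of the methyl ester; the acetals are stable to base and to a brief cold acidification to pH 4.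

Step 12
Reactants: 17 1-[2-hydroxy-4,6-bis(methoxymethoxy)-3,5-bis(3-methylbut-2-enyl)phenyl]-2-methoxyethanone; 20 3,4-bis(methoxymethoxy)benzoic acid
Product: 21 2-(2-methoxyacetyl)-3,5-bis(methoxymethoxy)-4,6-bis(3-methylbut-2-enyl)phenyl 3,4-bis(methoxymethoxy)benzoate
Conditions: EDC·HCl, DMAP, CH2Cl2, rt
Reagents that add atoms: none
Why: Steglich esterification; the acylpyridinium formed from 20 should acylate the hindered, hydrogen-bonded phenol without an acid chloride, which the acetals of 20 would not survive.

Step 13
Reactants: 21 2-(2-methoxyacetyl)-3,5-bis(methoxymethoxy)-4,6-bis(3-methylbut-2-enyl)phenyl 3,4-bis(methoxymethoxy)benzoate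
Product: 22 1-[3,4-bis(methoxymethoxy)phenyl]-3-[2-hydroxy-4,6-bis(methoxymethoxy)-3,5-bis(3-methylbut-2-enyl)phenyl]-2-methoxypropane-1,3-dione
Conditions: LiHMDS, THF, −20 °C to rt; AcOH quench
Reagents that add atoms: none
Why: Baker–Venkataraman rearrangement: the enolate of the methoxymethyl ketone, the only enolisable site, attacks the neighbouring aryl ester through a six-membered transition state and the phenoxide is released, forming the C2–C3 bond of the flavone.

Step 14
Reactants: 22 1-[3,4-bis(methoxymethoxy)phenyl]-3-[2-hydroxy-4,6-bis(methoxymethoxy)-3,5-bis(3-methylbut-2-enyl)phenyl]-2-methoxypropane-1,3-dione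
Product: 24 broussoflavonol B (2-(3,4-dihydroxyphenyl)-5,7-dihydroxy-3-methoxy-6,8-bis(3-methylbut-2-enyl)chromen-4-one), via protected flavone 23 (not isolated)
Conditions: HCl (3 M aq.), MeOH–THF, 45 °C
Reagents that add atoms: none
Why: Acid-catalysed cyclodehydration of the ortho-hydroxyaryl 1,3-diketone closes ring C, and methanolysis removes the four acetals. Ring A of 22 is symmetric, so closure through either ortho oxygen gives the same flavone; dilute acid at moderate temperature is chosen to spare the prenyl groups.

## Compound list

1 | phloroglucinol | Oc1cc(O)cc(O)c1 | starting material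
2 | 3,5-bis(methoxymethoxy)phenol | COCOc1cc(O)cc(OCOC)c1 | intermediate
3 | [3,5-bis(methoxymethoxy)phenoxy]tri(propan-2-yl)silane | COCOc1cc(OCOC)cc(O[Si](C(C)C)(C(C)C)C(C)C)c1 | intermediate
4 | prenyl bromide (1-bromo-3-methylbut-2-ene) | CC(C)=CCBr | starting material
5 | [2,6-bis(methoxymethoxy)-4-(triisopropylsilyloxy)phenyl]lithium | [Li]c1c(OCOC)cc(O[Si](C(C)C)(C(C)C)C(C)C)cc1OCOC | intermediate
6 | [3,5-bis(methoxymethoxy)-4-(3-methylbut-2-enyl)phenoxy]tri(propan-2-yl)silane | COCOc1cc(O[Si](C(C)C)(C(C)C)C(C)C)cc(OCOC)c1CC=C(C)C | intermediate
7 | tetrabutylammonium 3,5-bis(methoxymethoxy)-4-(3-methylbut-2-enyl)phenoxide | COCOc1cc([O-])cc(OCOC)c1CC=C(C)C.CCCC[N+](CCCC)(CCCC)CCCC | intermediate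
8 | 3,5-bis(methoxymethoxy)-4-(3-methylbut-2-enyl)phenyl N,N-diethylcarbamate | CCN(CC)C(=O)Oc1cc(OCOC)c(CC=C(C)C)c(OCOC)c1 | intermediate
9 | [2-(diethylcarbamoyloxy)-4,6-bis(methoxymethoxy)-5-(3-methylbut-2-enyl)phenyl]lithium | [Li]c1c(OC(=O)N(CC)CC)cc(OCOC)c(CC=C(C)C)c1OCOC | intermediate
10 | 3,5-bis(methoxymethoxy)-4-(3-methylbut-2-enyl)-2-(trimethylsilyl)phenyl N,N-diethylcarbamate | CCN(CC)C(=O)Oc1cc(OCOC)c(CC=C(C)C)c(OCOC)c1[Si](C)(C)C | intermediate
11 | [2-(diethylcarbamoyloxy)-4,6-bis(methoxymethoxy)-5-(3-methylbut-2-enyl)-3-(trimethylsilyl)phenyl]lithium | [Li]c1c(OCOC)c(CC=C(C)C)c(OCOC)c([Si](C)(C)C)c1OC(=O)N(CC)CC | intermediate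
12 | 3,5-bis(methoxymethoxy)-2,4-bis(3-methylbut-2-enyl)-6-(trimethylsilyl)phenyl N,N-diethylcarbamate | CCN(CC)C(=O)Oc1c(CC=C(C)C)c(OCOC)c(CC=C(C)C)c(OCOC)c1[Si](C)(C)C | intermediate
13 | 3,5-bis(methoxymethoxy)-2,4-bis(3-methylbut-2-enyl)-6-(trimethylsilyl)phenol | COCOc1c(CC=C(C)C)c(O)c([Si](C)(C)C)c(OCOC)c1CC=C(C)C | intermediate
14 | 3,5-bis(methoxymethoxy)-2,4-bis(3-methylbut-2-enyl)-6-(trimethylsilyl)phenyl trifluoromethanesulfonate | COCOc1c(CC=C(C)C)c(OCOC)c([Si](C)(C)C)c(OS(=O)(=O)C(F)(F)F)c1CC=C(C)C | intermediate
15 | methoxyacetic acid | COCC(=O)O | starting material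
16 | 3,5-bis(methoxymethoxy)-4,6-bis(3-methylbut-2-enyl)benzyne (1,2-didehydrobenzene) | COCOC1=C(CC=C(C)C)C#CC(OCOC)=C1CC=C(C)C | intermediate
17 | 1-[2-hydroxy-4,6-bis(methoxymethoxy)-3,5-bis(3-methylbut-2-enyl)phenyl]-2-methoxyethanone | COCC(=O)c1c(O)c(CC=C(C)C)c(OCOC)c(CC=C(C)C)c1OCOC | intermediate
18 | methyl 3,4-dihydroxybenzoate | COC(=O)c1ccc(O)c(O)c1 | starting material
19 | methyl 3,4-bis(methoxymethoxy)benzoate | COCOc1ccc(C(=O)OC)cc1OCOC | intermediate
20 | 3,4-bis(methoxymethoxy)benzoic acid | COCOc1ccc(C(=O)O)cc1OCOC | intermediate
21 | 2-(2-methoxyacetyl)-3,5-bis(methoxymethoxy)-4,6-bis(3-methylbut-2-enyl)phenyl 3,4-bis(methoxymethoxy)benzoate | COCC(=O)c1c(OC(=O)c2ccc(OCOC)c(OCOC)c2)c(CC=C(C)C)c(OCOC)c(CC=C(C)C)c1OCOC | intermediate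
22 | 1-[3,4-bis(methoxymethoxy)phenyl]-3-[2-hydroxy-4,6-bis(methoxymethoxy)-3,5-bis(3-methylbut-2-enyl)phenyl]-2-methoxypropane-1,3-dione | COC(C(=O)c1ccc(OCOC)c(OCOC)c1)C(=O)c1c(O)c(CC=C(C)C)c(OCOC)c(CC=C(C)C)c1OCOC | intermediate
23 | 2-[3,4-bis(methoxymethoxy)phenyl]-3-methoxy-5,7-bis(methoxymethoxy)-6,8-bis(3-methylbut-2-enyl)chromen-4-one | COc1c(-c2ccc(OCOC)c(OCOC)c2)oc2c(CC=C(C)C)c(OCOC)c(CC=C(C)C)c(OCOC)c2c1=O | intermediate
24 | broussoflavonol B | COc1c(-c2ccc(O)c(O)c2)oc2c(CC=C(C)C)c(O)c(CC=C(C)C)c(O)c2c1=O | target

## Step count and least certain steps

Total: 14 steps. Longest linear sequence: 12 steps (steps 1 to 9, then 12, 13 and 14); the ring B acid 20 is made in two steps (10 and 11) and joins at step 12.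

**Step 9 (key step).** Several processes could divert it:
- protonation of the aryl anion before the acyl shift, which would stop at simple O-arylation;
- addition with the reverse regiochemistry, if the steric effect of the C8 prenyl group outweighs the inductive effect of the C5 oxygen;
- attack of fluoride at sulfur of the triflate in place of silicon, in this crowded ring;
- ene reaction of the aryne with a prenyl group of a second molecule.

The fallback reaches 17 without an aryne. It sets out from 1, which is converted into 1,3,5-tris(methoxymethoxy)benzene F1. Two rounds of ortho-lithiation and prenylation with 4 give 1,3,5-tris(methoxymethoxy)-2-(3-methylbut-2-enyl)benzene F2 and then 1,3,5-tris(methoxymethoxy)-2,4-bis(3-methylbut-2-enyl)benzene F3. A third lithiation at the last ring position and acylation with the N-methoxy-N-methylamide of methoxyacetic acid give 2-methoxy-1-[2,4,6-tris(methoxymethoxy)-3,5-bis(3-methylbut-2-enyl)phenyl]ethanone F4, which is the same compound as A6. Brief treatment with catalytic acid in methanol at 0 °C removes one of the two equivalent acetals ortho to the carbonyl, assisted by that carbonyl, and the route is rejoined at 17.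

**Step 6.** The lithiated carbamate 11 could undergo an anionic ortho-Fries shift of the carbamoyl group before it is alkylated, and copper-mediated substitution could occur partly at the tertiary end of the allyl system. The fallback places this prenyl group by a sigmatropic shift. It sets out from 10, whose carbamate is cleaved with LiAlH4 to 3,5-bis(methoxymethoxy)-4-(3-methylbut-2-enyl)-2-(trimethylsilyl)phenol F5. O-Alkylation with tert-butyl 2-methylbut-3-en-2-yl carbonate and Pd(PPh3)4 (zerovalent palladium) gives the tertiary allyl ether {2,4-bis(methoxymethoxy)-6-[(2-methylbut-3-en-2-yl)oxy]-3-(3-methylbut-2-enyl)phenyl}trimethylsilane F6. Heating brings about an aromatic Claisen rearrangement to the only free ortho position, and the route is rejoined at 13.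

**Step 13.** Enolisation and acyl transfer at the twisted, di-ortho-substituted ketone could be slow, so that base-induced loss of the aroyl group back to 17 competes. The fallback replaces the intramolecular shift by an intermolecular C-acylation: it sets out from 17 and ester 19, treats 17 with excess LiHMDS to form the phenoxide–enolate dianion, and lets this attack the methyl ester, rejoining the route at 22.

**Step 14.** Acid could add the C5 and C7 hydroxyls, once free, across the prenyl double bonds (chroman formation), or add methanol or water to them. The fallback separates ring closure from deprotection and removes the acetals without protic acid. It sets out from 22, which is cyclodehydrated in acetic acid buffered with NaOAc at 80 °C to isolated 23. Treatment with TMSOTf and 2,2′-bipyridyl in CH2Cl2 at 0 °C exchanges the four aryl acetals for silyl ethers, giving 2-[3,4-bis(trimethylsilyloxy)phenyl]-3-methoxy-6,8-bis(3-methylbut-2-enyl)-5,7-bis(trimethylsilyloxy)chromen-4-one F7. Aqueous work-up hydrolyses the silyl ethers, and the route is rejoined at 24.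

## Further compounds

F1 | step 9 | 1,3,5-tris(methoxymethoxy)benzene | COCOc1cc(OCOC)cc(OCOC)c1
F2 | step 9 | 1,3,5-tris(methoxymethoxy)-2-(3-methylbut-2-enyl)benzene | COCOc1cc(OCOC)c(CC=C(C)C)c(OCOC)c1
F3 | step 9 | 1,3,5-tris(methoxymethoxy)-2,4-bis(3-methylbut-2-enyl)benzene | COCOc1cc(OCOC)c(CC=C(C)C)c(OCOC)c1CC=C(C)C
F4 | step 9 | 2-methoxy-1-[2,4,6-tris(methoxymethoxy)-3,5-bis(3-methylbut-2-enyl)phenyl]ethanone | COCC(=O)c1c(OCOC)c(CC=C(C)C)c(OCOC)c(CC=C(C)C)c1OCOC
F5 | step 6 | 3,5-bis(methoxymethoxy)-4-(3-methylbut-2-enyl)-2-(trimethylsilyl)phenol | COCOc1cc(O)c([Si](C)(C)C)c(OCOC)c1CC=C(C)C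
F6 | step 6 | {2,4-bis(methoxymethoxy)-6-[(2-methylbut-3-en-2-yl)oxy]-3-(3-methylbut-2-enyl)phenyl}trimethylsilane | C=CC(C)(C)Oc1cc(OCOC)c(CC=C(C)C)c(OCOC)c1[Si](C)(C)C
F0 | step 13 | none | none
F7 | step 14 | 2-[3,4-bis(trimethylsilyloxy)phenyl]-3-methoxy-6,8-bis(3-methylbut-2-enyl)-5,7-bis(trimethylsilyloxy)chromen-4-one | COc1c(-c2ccc(O[Si](C)(C)C)c(O[Si](C)(C)C)c2)oc2c(CC=C(C)C)c(O[Si](C)(C)C)c(CC=C(C)C)c(O[Si](C)(C)C)c2c1=O
A1 | alternative 1 | 2,4-bis(3-methylbut-2-enyl)-3,5-bis(triisopropylsilyloxy)phenol | Oc1cc(O[Si](C(C)C)(C(C)C)C(C)C)c(CC=C(C)C)c(O[Si](C(C)C)(C(C)C)C(C)C)c1CC=C(C)C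
A2 | alternative 1 | 2-(3-methylbut-2-enyl)-3-(triisopropylsilyloxy)cyclobut-2-en-1-one | O=C1CC(O[Si](C(C)C)(C(C)C)C(C)C)=C1CC=C(C)C
A3 | alternative 1 | (5-methylhex-4-en-1-ynyloxy)tri(propan-2-yl)silane | CC(C)=CCC#CO[Si](C(C)C)(C(C)C)C(C)C
A4 | alternative 2 | 3-[3,4-bis(methoxymethoxy)phenyl]-4-methoxy-5-[2,4,6-tris(methoxymethoxy)-3,5-bis(3-methylbut-2-enyl)phenyl]isoxazole | COCOc1ccc(-c2noc(-c3c(OCOC)c(CC=C(C)C)c(OCOC)c(CC=C(C)C)c3OCOC)c2OC)cc1OCOC
A5 | alternative 2 | 3,4-bis(methoxymethoxy)benzonitrile oxide | COCOc1ccc(C#[N+][O-])cc1OCOC
A6 | alternative 2 | 2-methoxy-1-[2,4,6-tris(methoxymethoxy)-3,5-bis(3-methylbut-2-enyl)phenyl]ethanone | COCC(=O)c1c(OCOC)c(CC=C(C)C)c(OCOC)c(CC=C(C)C)c1OCOC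
A7 | alternative 3 | 2-[3,4-bis(methoxymethoxy)phenyl]-3-methoxy-5,7-bis(methoxymethoxy)-6,8-bis(3-methylbut-2-enyl)chromen-4-one | COc1c(-c2ccc(OCOC)c(OCOC)c2)oc2c(CC=C(C)C)c(OCOC)c(CC=C(C)C)c(OCOC)c2c1=O
A8 | alternative 3 | 2-{(Z)-1-[3,4-bis(methoxymethoxy)phenyl]-2-methoxyethenoxy}-4,6-bis(methoxymethoxy)-3,5-bis(3-methylbut-2-enyl)benzoic acid | CO/C=C(\Oc1c(C(=O)O)c(OCOC)c(CC=C(C)C)c(OCOC)c1CC=C(C)C)c1ccc(OCOC)c(OCOC)c1
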